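**Plan**

- Retrosynthesis: ring B is taken apart first, at its three bonds C(OMe)–CH, C(chain)–C(OH) and C(OH)–CH, into the (S,E)-enyne 13, one CO ligand and the vinyl(methoxy)carbene complex 16 (Dötz benzannulation). The hydroquinone is reached from the 4-methoxyphenol through the quinone.
- Enabling feature: ring B is a 1,4-dioxygenated benzene whose only carbon substituent, C5 of the chain, lies ortho to one oxygen and whose other three ring carbons are CH. A carbene carbon (C–OMe), a CO (C–OH), a vinyl group (two CH) and a terminal alkyne (C–chain and CH) assemble exactly this pattern.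
- The enyne is cut at C5–alkyne (Negishi), C4=C5 (Takai) and C1–ring A (B-alkyl Suzuki–Miyaura), which leads to ring A bromide 4 and the vinyl carbinol ether 8.
- Forward: ring A is bought as 4-bromo-3,5-dimethylphenol, formylated and protected. The chain is grown from (R)-2-methylglycidol, joined to ring A and extended to the enyne. Ring B is then built on the alkyne, and oxidation, reduction and deprotection finish the synthesis.
- Stereochemistry: C3 comes from (R)-2-methylglycidol and is never a reacting centre (the epoxide is opened at its CH2 group), which gives 3S. The E alkene comes from the Takai olefination.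

Key step: step 12

Remark: the aryl dimethyl acetal (4 and all later acetal-bearing compounds) is assumed to be chromatographed on triethylamine-deactivated silica, since electron-rich benzaldehyde acetals hydrolyse on acidic silica.

**Route**

Step 1
Reactants: 1 4-bromo-3,5-dimethylphenol
Product: 2 3-bromo-6-hydroxy-2,4-dimethylbenzaldehyde
Conditions: MgCl2, Et3N, (CH2O)n, MeCN, reflux
Reagents that add atoms: paraformaldehyde (formaldehyde), C=O
Why: Casnati–Skattebøl ortho-formylation, in which the magnesium phenoxide of 1 directs formaldehyde to the position ortho to oxygen (both ortho positions are equivalent and the para position carries bromine) and a second formaldehyde oxidises the benzylic alkoxide to the aldehyde by hydride transfer.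

Step 2
Reactants: 2 3-bromo-6-hydroxy-2,4-dimethylbenzaldehyde
Product: 3 3-bromo-2,4-dimethyl-6-(triisopropylsilyloxy)benzaldehyde
Conditions: TIPSOTf, 2,6-lutidine, CH2Cl2, 0 °C → rt
Reagents that add atoms: triisopropylsilyl triflate, CC(C)[Si](OS(=O)(=O)C(F)(F)F)(C(C)C)C(C)C
Why: O-silylation of the hydrogen-bonded phenol with the reactive silyl triflate gives a bulky aryl TIPS ether that tolerates the basic and organometallic steps ahead and is removed by fluoride at the end.

Step 3
Reactants: 3 3-bromo-2,4-dimethyl-6-(triisopropylsilyloxy)benzaldehyde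
Product: 4 [4-bromo-2-(dimethoxymethyl)-3,5-dimethylphenoxy]triisopropylsilane (ring A bromide)
Conditions: HC(OMe)3, p-TsOH·H2O (cat.), MeOH, rt; Et3N quench
Reagents that add atoms: trimethyl orthoformate, COC(OC)OC; methanol, CO
Why: Acid-catalysed acetalisation driven by trimethyl orthoformate as water scavenger masks the aryl aldehyde, which would otherwise compete in the Takai olefination of step 9, as an acetal that later falls off at pH 5 once the ortho phenol is free.

Step 4
Reactants: 5 (R)-2-methylglycidol
Product: 6 (S)-triethyl[(2-methyloxiran-2-yl)methoxy]silane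
Conditions: TESCl, imidazole, CH2Cl2, 0 °C
Reagents that add atoms: chlorotriethylsilane, CC[Si](Cl)(CC)CC
Why: Standard O-silylation of the primary alcohol leaves the epoxide and its quaternary stereocenter untouched (the descriptor changes from R to S only because the CIP priorities change).

Step 5
Reactants: 6 (S)-triethyl[(2-methyloxiran-2-yl)methoxy]silane
Product: 7 (S)-2-methyl-1-(triethylsilyloxy)but-3-en-2-ol
Conditions: Me3SI, n-BuLi, THF, −10 °C → rt
Reagents that add atoms: trimethylsulfonium iodide, C[S+](C)C.[I-]
Why: One-carbon homologation of an epoxide to an allylic alcohol with excess dimethylsulfonium methylide, in which the ylide opens the epoxide at its unsubstituted CH2, a second equivalent turns the betaine into a new sulfur ylide that eliminates dimethyl sulfide to leave the vinyl group, and no bond to the quaternary carbon is broken, so the configuration of 5 is carried over (a silyl shift between the two oxygens would be harmless because step 6 silylates the remaining hydroxyl).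

Step 6
Reactants: 7 (S)-2-methyl-1-(triethylsilyloxy)but-3-en-2-ol
Product: 8 (S)-3-methyl-3,4-bis(triethylsilyloxy)but-1-ene
Conditions: TESOTf, 2,6-lutidine, CH2Cl2, −78 → 0 °C
Reagents that add atoms: triethylsilyl triflate, CC[Si](CC)(CC)OS(=O)(=O)C(F)(F)F
Why: Silylation of the hindered tertiary alcohol with the silyl triflate gives a bis(triethylsilyl) ether whose primary and tertiary Si–O bonds can later be told apart.

Step 7
Reactants: 8 (S)-3-methyl-3,4-bis(triethylsilyloxy)but-1-ene; 4 [4-bromo-2-(dimethoxymethyl)-3,5-dimethylphenoxy]triisopropylsilane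
Product: 10 {2-(dimethoxymethyl)-3,5-dimethyl-4-[(S)-3-methyl-3,4-bis(triethylsilyloxy)butyl]phenoxy}triisopropylsilane, via alkylborane 9 (not isolated)
Conditions: 9-BBN, THF, rt; then 4, Pd(OAc)2, SPhos, K3PO4 (aq), THF, 65 °C
Reagents that add atoms: none
Why: Anti-Markovnikov hydroboration of the monosubstituted alkene with 9-BBN followed by B-alkyl Suzuki–Miyaura coupling, for which the bulky electron-rich biaryl phosphine SPhos is chosen because the bromide of 4 is flanked by two methyl groups, forms the C1–ring A bond without touching the stereocenter.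

Step 8
Reactants: 10 {2-(dimethoxymethyl)-3,5-dimethyl-4-[(S)-3-methyl-3,4-bis(triethylsilyloxy)butyl]phenoxy}triisopropylsilane
Product: 11 (S)-4-[3-(dimethoxymethyl)-2,6-dimethyl-4-(triisopropylsilyloxy)phenyl]-2-methyl-2-(triethylsilyloxy)butanal
Conditions: (COCl)2, DMSO, CH2Cl2, −78 → −30 °C; then Et3N, → 0 °C
Reagents that add atoms: none
Why: Swern oxidation applied directly to the silyl ether, in which the chlorosulfonium reagent cleaves only the less hindered primary Si–O bond and the resulting alkoxysulfonium ion collapses to the aldehyde while the tertiary TES and aryl TIPS ethers stay; the aldehyde has no α-hydrogen, so C3 cannot epimerise.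

Step 9
Reactants: 11 (S)-4-[3-(dimethoxymethyl)-2,6-dimethyl-4-(triisopropylsilyloxy)phenyl]-2-methyl-2-(triethylsilyloxy)butanal
Product: 12 {2-(dimethoxymethyl)-4-[(S,E)-5-iodo-3-methyl-3-(triethylsilyloxy)pent-4-en-1-yl]-3,5-dimethylphenoxy}triisopropylsilane
Conditions: CrCl2, CHI3, THF/1,4-dioxane, 0 °C → rt
Reagents that add atoms: iodoform, IC(I)I
Why: Takai olefination, in which the geminal dichromium species formed from CHI3 and CrCl2 adds to the aldehyde and anti-periplanar elimination from the more stable adduct gives the E vinyl iodide, with the acetal and silyl ethers inert to the reagent.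

Step 10
Reactants: 12 {2-(dimethoxymethyl)-4-[(S,E)-5-iodo-3-methyl-3-(triethylsilyloxy)pent-4-en-1-yl]-3,5-dimethylphenoxy}triisopropylsilane
Product: 13 {2-(dimethoxymethyl)-3,5-dimethyl-4-[(S,E)-3-methyl-3-(triethylsilyloxy)hept-4-en-6-yn-1-yl]phenoxy}triisopropylsilane
Conditions: HC≡CMgBr, ZnBr2, THF, 0 °C; then 12, Pd(PPh3)4, THF, rt
Reagents that add atoms: ethynylmagnesium bromide, C#C[Mg]Br
Why: Negishi coupling of the alkenyl iodide with ethynylzinc bromide under zerovalent palladium catalysis proceeds with retention of the E geometry and gives the terminal enyne directly, so no alkyne protecting group has to be removed.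

Step 11
Reactants: 14 chromium hexacarbonyl, Cr(CO)6
Product: 16 pentacarbonyl[methoxy(vinyl)carbene]chromium, via lithium acylchromate 15 (not isolated)
Conditions: Sn(CH=CH2)4, MeLi, Et2O, 0 °C; Cr(CO)6, Et2O, 0 °C → rt; then Me3OBF4, CH2Cl2, 0 °C
Reagents that add atoms: tetravinylstannane, C=C[Sn](C=C)(C=C)C=C; trimethyloxonium tetrafluoroborate, C[O+](C)C.F[B-](F)(F)F
Why: Fischer carbene synthesis, in which vinyllithium adds to a CO ligand of Cr(CO)6 to give the acylchromate 15 and the hard methylating agent Me3OBF4 alkylates it on oxygen; the complex is kept cold and used at once because the parent vinyl complex polymerises on standing.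

Step 12
Reactants: 13 {2-(dimethoxymethyl)-3,5-dimethyl-4-[(S,E)-3-methyl-3-(triethylsilyloxy)hept-4-en-6-yn-1-yl]phenoxy}triisopropylsilane; 16 pentacarbonyl[methoxy(vinyl)carbene]chromium
Product: 18 2-{(S,E)-5-[3-(dimethoxymethyl)-2,6-dimethyl-4-(triisopropylsilyloxy)phenyl]-3-methyl-3-(triethylsilyloxy)pent-1-en-1-yl}-4-methoxyphenol, via tricarbonylchromium phenol complex 17 (not isolated)
Conditions: THF (degassed), 50 °C, Ar, fresh 16 added in portions; then air, Et2O, rt
Reagents that add atoms: none
Why: Loss of one CO from zerovalent chromium in 16 opens a site for the terminal alkyne of 13, which inserts into the Cr=C bond with its CH terminus bonded to the carbene carbon; CO insertion gives a chromium-bound dienylketene that cyclises and tautomerises to the phenol, held on Cr(CO)3 as 17 until air sets 18 free. This is the Dötz benzannulation of an alkenyl(alkoxy)carbene chromium complex with a terminal alkyne, a reaction type that accepts conjugated enynes as the alkyne partner. Ring B is closed by a thermal 6π electrocyclisation of the dienylketene that joins the former CO carbon to the vinyl CH2 carbon, after the two insertions have made the carbene C–alkyne CH bond and the alkyne C–CO bond. No stereocenter is created, and the C3 silyl ether and the E alkene are spectators under these neutral conditions. The selectivity needed is the regiochemistry of alkyne insertion, which the steric difference between H and the alkenyl substituent of the terminal alkyne secures, so the chain carbon lies next to the new phenolic carbon and the methoxy group para to the hydroxyl. Phenol formation, not cyclobutenone or furan formation, is the normal course for alkenyl carbenes in THF, and adding fresh 16 in portions offsets its polymerisation.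

Step 13
Reactants: 18 2-{(S,E)-5-[3-(dimethoxymethyl)-2,6-dimethyl-4-(triisopropylsilyloxy)phenyl]-3-methyl-3-(triethylsilyloxy)pent-1-en-1-yl}-4-methoxyphenol
Product: 20 2-{(S,E)-5-[3-(dimethoxymethyl)-2,6-dimethyl-4-(triisopropylsilyloxy)phenyl]-3-methyl-3-(triethylsilyloxy)pent-1-en-1-yl}benzene-1,4-diol, via vinylquinone 19 (not isolated)
Conditions: PhI(OAc)2, NaHCO3, MeCN/H2O, 0 °C; then Na2S2O4 (aq), EtOAc, rt
Reagents that add atoms: water, O
Why: Oxidative demethylation of a 4-methoxyphenol by PhI(OAc)2 in aqueous acetonitrile (ligand exchange at iodine, attack of water para to the phenol oxygen, loss of methanol) gives the 1,4-benzoquinone 19, which Na2S2O4 reduces in the same flask to the hydroquinone so that the reactive vinylquinone is never stored, and the bicarbonate buffer keeps the acetal and silyl ethers intact.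

Step 14
Reactants: 20 2-{(S,E)-5-[3-(dimethoxymethyl)-2,6-dimethyl-4-(triisopropylsilyloxy)phenyl]-3-methyl-3-(triethylsilyloxy)pent-1-en-1-yl}benzene-1,4-diol
Product: 22 3-[(S,E)-5-(2,5-dihydroxyphenyl)-3-hydroxy-3-methylpent-4-en-1-yl]-6-hydroxy-2,4-dimethylbenzaldehyde (CNP0159341.1), via desilylated dimethyl acetal 21 (not isolated)
Conditions: TBAF, AcOH, THF, 0 °C → rt, Ar; then NaOAc/AcOH buffer (pH 5), THF/H2O, rt
Reagents that add atoms: water, O
Why: Fluoride-mediated desilylation buffered with acetic acid cleaves the aryl TIPS and tertiary TES ethers without generating phenoxides that would air-oxidise, and the ortho-hydroxy benzaldehyde dimethyl acetal 21 then hydrolyses at pH 5, an acidity too low to ionise the tertiary styryl carbinol, so C3 keeps its S configuration.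

**Compound list**

1 | 4-bromo-3,5-dimethylphenol | Cc1cc(O)cc(C)c1Br | starting material
2 | 3-bromo-6-hydroxy-2,4-dimethylbenzaldehyde | Cc1cc(O)c(C=O)c(C)c1Br | intermediate
3 | 3-bromo-2,4-dimethyl-6-(triisopropylsilyloxy)benzaldehyde | Cc1cc(O[Si](C(C)C)(C(C)C)C(C)C)c(C=O)c(C)c1Br | intermediate
4 | [4-bromo-2-(dimethoxymethyl)-3,5-dimethylphenoxy]triisopropylsilane | Cc1cc(O[Si](C(C)C)(C(C)C)C(C)C)c(C(OC)OC)c(C)c1Br | intermediate
5 | (R)-2-methylglycidol | C[C@@]1(CO)CO1 | starting material
6 | (S)-triethyl[(2-methyloxiran-2-yl)methoxy]silane (TES ether of 5) | C[C@@]1(CO[Si](CC)(CC)CC)CO1 | intermediate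
7 | (S)-2-methyl-1-(triethylsilyloxy)but-3-en-2-ol | C=C[C@](C)(O)CO[Si](CC)(CC)CC | intermediate
8 | (S)-3-methyl-3,4-bis(triethylsilyloxy)but-1-ene | C=C[C@](C)(O[Si](CC)(CC)CC)CO[Si](CC)(CC)CC | intermediate
9 | 9-[(S)-3-methyl-3,4-bis(triethylsilyloxy)butyl]-9-borabicyclo[3.3.1]nonane (formed in the flask) | C1CCC2CCCC1B2CC[C@](C)(O[Si](CC)(CC)CC)CO[Si](CC)(CC)CC | intermediate
10 | {2-(dimethoxymethyl)-3,5-dimethyl-4-[(S)-3-methyl-3,4-bis(triethylsilyloxy)butyl]phenoxy}triisopropylsilane | Cc1cc(O[Si](C(C)C)(C(C)C)C(C)C)c(C(OC)OC)c(C)c1CC[C@](C)(O[Si](CC)(CC)CC)CO[Si](CC)(CC)CC | intermediate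
11 | (S)-4-[3-(dimethoxymethyl)-2,6-dimethyl-4-(triisopropylsilyloxy)phenyl]-2-methyl-2-(triethylsilyloxy)butanal | Cc1cc(O[Si](C(C)C)(C(C)C)C(C)C)c(C(OC)OC)c(C)c1CC[C@](C)(O[Si](CC)(CC)CC)C=O | intermediate
12 | {2-(dimethoxymethyl)-4-[(S,E)-5-iodo-3-methyl-3-(triethylsilyloxy)pent-4-en-1-yl]-3,5-dimethylphenoxy}triisopropylsilane | Cc1cc(O[Si](C(C)C)(C(C)C)C(C)C)c(C(OC)OC)c(C)c1CC[C@](C)(O[Si](CC)(CC)CC)/C=C/I | intermediate
13 | {2-(dimethoxymethyl)-3,5-dimethyl-4-[(S,E)-3-methyl-3-(triethylsilyloxy)hept-4-en-6-yn-1-yl]phenoxy}triisopropylsilane | Cc1cc(O[Si](C(C)C)(C(C)C)C(C)C)c(C(OC)OC)c(C)c1CC[C@](C)(O[Si](CC)(CC)CC)/C=C/C#C | intermediate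
14 | chromium hexacarbonyl, Cr(CO)6 | O=C=[Cr](=C=O)(=C=O)(=C=O)(=C=O)=C=O | starting material
15 | lithium pentacarbonyl(acryloyl)chromate (formed in the flask) | [Li+].C=CC([O-])=[Cr](=C=O)(=C=O)(=C=O)(=C=O)=C=O | intermediate
16 | pentacarbonyl[methoxy(vinyl)carbene]chromium | C=CC(OC)=[Cr](=C=O)(=C=O)(=C=O)(=C=O)=C=O | intermediate
17 | tricarbonylchromium complex of 18, bound η6 to ring B (formed in the flask; the η6 bond is written as a dot) | Cc1cc(O[Si](C(C)C)(C(C)C)C(C)C)c(C(OC)OC)c(C)c1CC[C@](C)(O[Si](CC)(CC)CC)/C=C/c1cc(OC)ccc1O.O=C=[Cr](=C=O)=C=O | intermediate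
18 | 2-{(S,E)-5-[3-(dimethoxymethyl)-2,6-dimethyl-4-(triisopropylsilyloxy)phenyl]-3-methyl-3-(triethylsilyloxy)pent-1-en-1-yl}-4-methoxyphenol | Cc1cc(O[Si](C(C)C)(C(C)C)C(C)C)c(C(OC)OC)c(C)c1CC[C@](C)(O[Si](CC)(CC)CC)/C=C/c1cc(OC)ccc1O | intermediate
19 | 2-{(S,E)-5-[3-(dimethoxymethyl)-2,6-dimethyl-4-(triisopropylsilyloxy)phenyl]-3-methyl-3-(triethylsilyloxy)pent-1-en-1-yl}cyclohexa-2,5-diene-1,4-dione (formed in the flask) | Cc1cc(O[Si](C(C)C)(C(C)C)C(C)C)c(C(OC)OC)c(C)c1CC[C@](C)(O[Si](CC)(CC)CC)/C=C/C1=CC(=O)C=CC1=O | intermediate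
20 | 2-{(S,E)-5-[3-(dimethoxymethyl)-2,6-dimethyl-4-(triisopropylsilyloxy)phenyl]-3-methyl-3-(triethylsilyloxy)pent-1-en-1-yl}benzene-1,4-diol | Cc1cc(O[Si](C(C)C)(C(C)C)C(C)C)c(C(OC)OC)c(C)c1CC[C@](C)(O[Si](CC)(CC)CC)/C=C/c1cc(O)ccc1O | intermediate
21 | 2-{(S,E)-5-[3-(dimethoxymethyl)-4-hydroxy-2,6-dimethylphenyl]-3-hydroxy-3-methylpent-1-en-1-yl}benzene-1,4-diol (formed in the flask) | Cc1cc(O)c(C(OC)OC)c(C)c1CC[C@](C)(O)/C=C/c1cc(O)ccc1O | intermediate
22 | 3-[(S,E)-5-(2,5-dihydroxyphenyl)-3-hydroxy-3-methylpent-4-en-1-yl]-6-hydroxy-2,4-dimethylbenzaldehyde (CNP0159341.1) | Cc1cc(O)c(C=O)c(C)c1CC[C@](C)(O)/C=C/c1cc(O)ccc1O | target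

**Totals**

Total step count: 14.
Longest linear sequence: 10 steps (steps 4, 5, 6, 7, 8, 9, 10, 12, 13, 14 from 5; the branch from 1 through steps 1, 2, 3 and then 7 onward is equally long).

**Steps most likely to fail**

Step 12. The parent vinyl carbene complex may polymerise or decompose thermally faster than it inserts the alkyne, and a second alkyne may be taken up. The fallback keeps the same ring construction but changes the carbene partner to a silicon-bearing surrogate that can be stored. It sets out from 13 and 14. Compound 14 is treated with (E)-2-(trimethylsilyl)vinyllithium (from (E)-(2-bromovinyl)trimethylsilane and t-BuLi) to give the lithium acylchromate F1, and Me3OBF4 converts this into pentacarbonyl{methoxy[(E)-2-(trimethylsilyl)vinyl]carbene}chromium F2. Heating F2 with 13 in THF forms the same three ring bonds. The cyclohexadienone intermediate is expected to aromatise by a 1,3-shift of silicon from carbon to oxygen and not by hydrogen tautomerisation, which gives the tricarbonylchromium complex F3 of the aryl trimethylsilyl ether. Air releases the free aryl trimethylsilyl ether F4, and brief K2CO3/MeOH at 0 °C removes the O–SiMe3 group, so the route is rejoined at 18.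

Step 7. Oxidative addition and transmetalation at the bromide flanked by two methyl groups may be slow, so that protodeboronation of the alkylborane or reduction of the aryl bromide takes over. The fallback replaces the sp3–sp2 coupling by an sp2–sp2 coupling followed by reduction. It sets out from 4 and 8. A Heck reaction (Pd2(dba)3, P(t-Bu)3, Cy2NMe, dioxane, 80 °C) should give the (S,E)-styrene F5 as a single alkene isomer, because only the benzylic β-hydrogens are available for elimination. Hydrogenation (H2, Pd/C, EtOAc with a little Et3N) then saturates the alkene, and the route is rejoined at 10.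

Step 8. Cleavage of the primary Si–O bond next to the quaternary carbon may be incomplete, and HCl liberated from the chlorosulfonium salt may cost the acetal. The fallback separates deprotection from oxidation. It sets out from 10. PPTS in MeOH/CH2Cl2 at 0 °C removes only the primary TES group and gives the primary alcohol F6; in methanol the dimethyl acetal can only exchange with itself. Dess–Martin periodinane with NaHCO3 in CH2Cl2 then oxidises F6 under neutral conditions, and the route is rejoined at 11.

**Further compounds**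

F1 | step 12 | lithium pentacarbonyl[(E)-3-(trimethylsilyl)acryloyl]chromate | [Li+].C[Si](C)(C)/C=C/C([O-])=[Cr](=C=O)(=C=O)(=C=O)(=C=O)=C=O
F2 | step 12 | pentacarbonyl{methoxy[(E)-2-(trimethylsilyl)vinyl]carbene}chromium | C[Si](C)(C)/C=C/C(OC)=[Cr](=C=O)(=C=O)(=C=O)(=C=O)=C=O
F3 | step 12 | tricarbonylchromium complex of F4, bound η6 to ring B (the η6 bond is written as a dot) | Cc1cc(O[Si](C(C)C)(C(C)C)C(C)C)c(C(OC)OC)c(C)c1CC[C@](C)(O[Si](CC)(CC)CC)/C=C/c1cc(OC)ccc1O[Si](C)(C)C.O=C=[Cr](=C=O)=C=O
F4 | step 12 | aryl trimethylsilyl ether of 18 | Cc1cc(O[Si](C(C)C)(C(C)C)C(C)C)c(C(OC)OC)c(C)c1CC[C@](C)(O[Si](CC)(CC)CC)/C=C/c1cc(OC)ccc1O[Si](C)(C)C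
F5 | step 7 | {2-(dimethoxymethyl)-3,5-dimethyl-4-[(S,E)-3-methyl-3,4-bis(triethylsilyloxy)but-1-en-1-yl]phenoxy}triisopropylsilane | Cc1cc(O[Si](C(C)C)(C(C)C)C(C)C)c(C(OC)OC)c(C)c1/C=C/[C@](C)(O[Si](CC)(CC)CC)CO[Si](CC)(CC)CC
F6 | step 8 | (S)-4-[3-(dimethoxymethyl)-2,6-dimethyl-4-(triisopropylsilyloxy)phenyl]-2-methyl-2-(triethylsilyloxy)butan-1-ol | Cc1cc(O[Si](C(C)C)(C(C)C)C(C)C)c(C(OC)OC)c(C)c1CC[C@](C)(O[Si](CC)(CC)CC)CO
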